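**Plan**
- Retrosynthesis first cuts the two aryl–CH2 bonds at the central ring B. This gives the acetyl dienone ring A (with the quaternary carbon), butanoylphloroglucinol (ring B) and the chromene (arene ring C, pyran ring D). Each bridge carbon is a Mannich CH2.
- Ring D is then cut at C4–C3 and O1–C2. C4 sits on arene carbon C4a, which is ortho to the oxygen-bearing C8a. C4 can therefore be a salicylaldehyde carbon that takes an isobutenyl group from boron and closes through the oxatriene O1=C8a–C4a=C4–C3=C2.
- Two allyl ethers leave free only the hydroxyl between formyl and butanoyl, which fixes the oxygen that becomes O1.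
- Forward order: ring B ketone, formyl ether, ring D (step 4), chromene–CH2–ring B (step 7), ring A joined last under the mildest conditions (step 10).
- Stereochemistry: the only stereocentre (quaternary C4 of ring A, R) comes from a palladium-catalysed asymmetric dearomative geranylation (step 9). The E alkene comes from geranyl acetate.

Key step: step 4

Remarks on the chemistry (assumptions):
- All β-triketone units are drawn in the enol tautomer of the target SMILES, and the descriptor R refers to that drawing.
- The sense of induction in step 9 cannot be read from precedent. The ligand antipode that leads to the (R) product would be assigned from the first run.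

**Step 1**
Reactants: 1 phloroglucinol; 2 butanoyl chloride
Product: 3 1-(2,4,6-trihydroxyphenyl)butan-1-one
Conditions: AlCl3 (3 equiv), PhNO2/CH2Cl2, 0 °C to 40 °C; aq. HCl work-up
Reagents that add atoms: butanoyl chloride, CCCC(=O)Cl
Why: Friedel–Crafts C-acylation of the symmetric, strongly activated triol should stop after one acyl group because the aryl ketone formed is deactivated.

**Step 2**
Reactants: 3 1-(2,4,6-trihydroxyphenyl)butan-1-one; 4 allyl bromide
Product: 5 1-[2-hydroxy-4,6-bis(prop-2-en-1-yloxy)phenyl]butan-1-one
Conditions: allyl bromide (2.1 equiv), K2CO3 (2.2 equiv), acetone, reflux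
Reagents that add atoms: allyl bromide, C=CCBr
Why: Williamson etherification should take the para hydroxyl and one ortho hydroxyl and leave the last ortho hydroxyl, held in a hydrogen bond to the ketone, free, as in the usual bis-O-alkylation of phloroacylphenones.

**Step 3**
Reactants: 5 1-[2-hydroxy-4,6-bis(prop-2-en-1-yloxy)phenyl]butan-1-one; 6 paraformaldehyde
Product: 7 3-butanoyl-2-hydroxy-4,6-bis(prop-2-en-1-yloxy)benzaldehyde
Conditions: MgCl2 (anhydrous, 3 equiv), Et3N (6 equiv), (CH2O)n (8 equiv), MeCN, 80 °C; cold aq. citric acid work-up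
Reagents that add atoms: formaldehyde (from paraformaldehyde), C=O
Why: Magnesium-phenoxide-directed ortho-formylation (hydroxymethylation, then hydride transfer to a second formaldehyde) can reach only the one ring carbon ortho to the single free phenol, the carbon between OH and O-allyl.

**Step 4**
Reactants: 7 3-butanoyl-2-hydroxy-4,6-bis(prop-2-en-1-yloxy)benzaldehyde; 8 (2-methylprop-1-en-1-yl)boronic acid; 9 dibenzylamine (catalyst)
Product: 12 1-[2,2-dimethyl-5,7-bis(prop-2-en-1-yloxy)-2H-chromen-8-yl]butan-1-one, via Petasis allylamine 10 (not isolated), via vinyl quinone methide 11 (not isolated)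
Conditions: 8 (1.5 equiv), Bn2NH (0.3 equiv), 1,4-dioxane, 90 °C
Reagents that add atoms: (2-methylprop-1-en-1-yl)boronic acid, CC(C)=CB(O)O
Why: Dibenzylamine condenses with the aldehyde of 7 to an iminium ion, the neighbouring free phenol binds 8 as a boronate, and the isobutenyl group passes within this complex to the iminium carbon (Petasis borono-Mannich step, C4–C3 bond); amine 10 then expels dibenzylamine at 90 °C to give the vinyl ortho-quinone methide 11, the oxatriene O=C8a–C4a=C4–C3=C2, whose closure forms O1–C2 and restores the arene. The closest known reaction type is the amine-catalysed condensation of salicylaldehydes with alkenylboronic acids to 2H-chromenes. Ring D closes by a thermal disrotatory oxa-6π electrocyclization driven by rearomatisation. No stereocentre remains, since the carbinamine carbon of 10 becomes sp2 and C2 carries two methyl groups. The step must choose between the two oxygens that flank the formyl carbon; the allyl ether on the 4-oxygen leaves only the 2-hydroxyl (between formyl and butanoyl) able to carry boron and to close, so only the 8-butanoyl chromene can form, and the hindered, chelated ketone should not form an iminium ion with the bulky amine.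

**Step 5**
Reactants: 12 1-[2,2-dimethyl-5,7-bis(prop-2-en-1-yloxy)-2H-chromen-8-yl]butan-1-one
Product: 13 1-(5,7-dihydroxy-2,2-dimethyl-2H-chromen-8-yl)butan-1-one
Conditions: Pd(PPh3)4 (5 mol%), morpholine (6 equiv), THF, rt
Reagents that add atoms: none
Why: Zerovalent palladium ionises both aryl allyl ethers (Tsuji–Trost deallylation) and morpholine traps the allyl groups under neutral conditions that cannot protonate or re-open the acid-sensitive 2,2-dimethylchromene.

**Step 6**
Reactants: 13 1-(5,7-dihydroxy-2,2-dimethyl-2H-chromen-8-yl)butan-1-one; 14 N,N-dimethylmethyleneiminium iodide (Eschenmoser's salt)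
Product: 15 1-{6-[(dimethylamino)methyl]-5,7-dihydroxy-2,2-dimethyl-2H-chromen-8-yl}butan-1-one
Conditions: 14 (1.05 equiv), Et3N (1.1 equiv), CH2Cl2, 0 °C to rt
Reagents that add atoms: N,N-dimethylmethyleneiminium iodide, C=[N+](C)C.[I-]
Why: Mannich aminomethylation should occur at C6, the only unsubstituted arene carbon, which lies between two hydroxyls.

**Step 7**
Reactants: 15 1-{6-[(dimethylamino)methyl]-5,7-dihydroxy-2,2-dimethyl-2H-chromen-8-yl}butan-1-one; 3 1-(2,4,6-trihydroxyphenyl)butan-1-one
Product: 17 1-{3-[(8-butanoyl-5,7-dihydroxy-2,2-dimethyl-2H-chromen-6-yl)methyl]-2,4,6-trihydroxyphenyl}butan-1-one, via chromene quinone methide 16 (not isolated)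
Conditions: 3 (4 equiv), 1,4-dioxane, 90 °C, slow N2 stream
Reagents that add atoms: none
Why: Thermal loss of Me2NH from the ortho-hydroxybenzylamine gives ortho-quinone methide 16, which is captured at carbon by 3 (Michael-type Friedel–Crafts alkylation with rearomatisation), the excess of 3 holding the reaction at mono-alkylation.

**Step 8**
Reactants: 18 2-methylbenzene-1,3,5-triol; 19 acetyl chloride
Product: 20 1-(2,4,6-trihydroxy-3-methylphenyl)ethan-1-one
Conditions: AlCl3 (3 equiv), PhNO2/CH2Cl2, 0 °C to 40 °C; aq. HCl work-up
Reagents that add atoms: acetyl chloride, CC(=O)Cl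
Why: Friedel–Crafts acylation at one of the two equivalent free ring carbons should stop at the mono-ketone because the product is deactivated.

**Step 9**
Reactants: 20 1-(2,4,6-trihydroxy-3-methylphenyl)ethan-1-one; 21 geranyl acetate
Product: 22 (4R)-2-acetyl-4-[(2E)-3,7-dimethylocta-2,6-dien-1-yl]-3,5-dihydroxy-4-methylcyclohexa-2,5-dien-1-one
Conditions: Pd2(dba)3·CHCl3 (2.5 mol%), DACH-phenyl Trost ligand (7.5 mol%, the enantiomer that delivers (R)-22), Cs2CO3 (1.0 equiv), 21 (1.0 equiv), degassed 1,4-dioxane, rt; dilute acid work-up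
Reagents that add atoms: geranyl acetate, CC(=O)OC/C=C(\C)CCC=C(C)C
Why: Proposed new method: zerovalent palladium with the bisphosphine ionises 21 to a π-geranyl complex of divalent palladium, and the caesium phenoxide of 20 attacks its unsubstituted CH2 terminus (linear product, E alkene kept, because the attacking carbon itself becomes quaternary) through the methyl-bearing ring carbon between two oxygens, the most electron-rich one, while any O-geranyl ether is re-ionised by palladium and drained to the C–C product; the chiral pocket of the ligand should tell apart the two faces of the flat phenoxide, whose flanks differ (acetyl-chelated hydroxyl on one side, oxygen next to CH on the other), and the quaternary centre cannot epimerise afterwards; the closest known reaction types are the palladium-catalysed intermolecular asymmetric allylic dearomatization of naphthols with this ligand class and the base-mediated geminal C-alkylation of alkylated acylphloroglucinols.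

**Step 10**
Reactants: 22 (4R)-2-acetyl-4-[(2E)-3,7-dimethylocta-2,6-dien-1-yl]-3,5-dihydroxy-4-methylcyclohexa-2,5-dien-1-one; 14 N,N-dimethylmethyleneiminium iodide; 17 1-{3-[(8-butanoyl-5,7-dihydroxy-2,2-dimethyl-2H-chromen-6-yl)methyl]-2,4,6-trihydroxyphenyl}butan-1-one
Product: 25 CNP0103039.1, via Mannich base 23 (not isolated), via methylene trione 24 (not isolated)
Conditions: 14 (0.98 equiv), Et3N (1.0 equiv), CH2Cl2, 0 °C; then 17 (1.2 equiv), 1,4-dioxane, 60 °C, N2; dilute citric acid work-up
Reagents that add atoms: N,N-dimethylmethyleneiminium iodide, C=[N+](C)C.[I-]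
Why: All of 22 is first aminomethylated at its only enolic CH (C6), so no nucleophilic 22 is left to dimerise, and gentle warming then expels Me2NH to give the 2-methylene-1,3-dione 24, a strong Michael acceptor that the single free arene carbon of ring B in 17 should capture (Mannich–Michael methylene bridging) without touching the quaternary stereocentre.

**Compound list**
1 | phloroglucinol (benzene-1,3,5-triol) | Oc1cc(O)cc(O)c1 | starting material
2 | butanoyl chloride | CCCC(=O)Cl | starting material
3 | 1-(2,4,6-trihydroxyphenyl)butan-1-one | CCCC(=O)c1c(O)cc(O)cc1O | intermediate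
4 | allyl bromide (3-bromoprop-1-ene) | C=CCBr | starting material
5 | 1-[2-hydroxy-4,6-bis(prop-2-en-1-yloxy)phenyl]butan-1-one | CCCC(=O)c1c(O)cc(OCC=C)cc1OCC=C | intermediate
6 | paraformaldehyde (written as its formaldehyde unit) | C=O | starting material
7 | 3-butanoyl-2-hydroxy-4,6-bis(prop-2-en-1-yloxy)benzaldehyde | CCCC(=O)c1c(O)c(C=O)c(OCC=C)cc1OCC=C | intermediate
8 | (2-methylprop-1-en-1-yl)boronic acid | CC(C)=CB(O)O | starting material
9 | dibenzylamine | C(NCc1ccccc1)c1ccccc1 | starting material
10 | 1-{3-[1-(dibenzylamino)-3-methylbut-2-en-1-yl]-2-hydroxy-4,6-bis(prop-2-en-1-yloxy)phenyl}butan-1-one (racemic, not isolated) | CCCC(=O)c1c(O)c(C(C=C(C)C)N(Cc2ccccc2)Cc2ccccc2)c(OCC=C)cc1OCC=C | intermediate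
11 | 2-butanoyl-6-(3-methylbut-2-en-1-ylidene)-3,5-bis(prop-2-en-1-yloxy)cyclohexa-2,4-dien-1-one (not isolated) | CCCC(=O)C1=C(OCC=C)C=C(OCC=C)C(=CC=C(C)C)C1=O | intermediate
12 | 1-[2,2-dimethyl-5,7-bis(prop-2-en-1-yloxy)-2H-chromen-8-yl]butan-1-one | CCCC(=O)c1c(OCC=C)cc(OCC=C)c2C=CC(C)(C)Oc12 | intermediate
13 | 1-(5,7-dihydroxy-2,2-dimethyl-2H-chromen-8-yl)butan-1-one | CCCC(=O)c1c(O)cc(O)c2C=CC(C)(C)Oc12 | intermediate
14 | N,N-dimethylmethyleneiminium iodide (Eschenmoser's salt) | C=[N+](C)C.[I-] | starting material
15 | 1-{6-[(dimethylamino)methyl]-5,7-dihydroxy-2,2-dimethyl-2H-chromen-8-yl}butan-1-one | CCCC(=O)c1c(O)c(CN(C)C)c(O)c2C=CC(C)(C)Oc12 | intermediate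
16 | 8-butanoyl-7-hydroxy-2,2-dimethyl-6-methylidene-2H-chromen-5(6H)-one (not isolated) | C=C1C(=O)C2=C(OC(C)(C)C=C2)C(C(=O)CCC)=C1O | intermediate
17 | 1-{3-[(8-butanoyl-5,7-dihydroxy-2,2-dimethyl-2H-chromen-6-yl)methyl]-2,4,6-trihydroxyphenyl}butan-1-one | CCCC(=O)c1c(O)cc(O)c(Cc2c(O)c3c(c(C(=O)CCC)c2O)OC(C)(C)C=C3)c1O | intermediate
18 | 2-methylbenzene-1,3,5-triol (2-methylphloroglucinol) | Cc1c(O)cc(O)cc1O | starting material
19 | acetyl chloride | CC(=O)Cl | starting material
20 | 1-(2,4,6-trihydroxy-3-methylphenyl)ethan-1-one | CC(=O)c1c(O)cc(O)c(C)c1O | intermediate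
21 | geranyl acetate, (2E)-3,7-dimethylocta-2,6-dien-1-yl acetate | CC(=O)OC/C=C(\C)CCC=C(C)C | starting material
22 | (4R)-2-acetyl-4-[(2E)-3,7-dimethylocta-2,6-dien-1-yl]-3,5-dihydroxy-4-methylcyclohexa-2,5-dien-1-one | C1=C(O)[C@@](C)(C/C=C(\C)CCC=C(C)C)C(O)=C(C(C)=O)C1=O | intermediate
23 | (4R)-2-acetyl-6-[(dimethylamino)methyl]-4-[(2E)-3,7-dimethylocta-2,6-dien-1-yl]-3,5-dihydroxy-4-methylcyclohexa-2,5-dien-1-one (not isolated) | CN(C)CC1=C(O)[C@@](C)(C/C=C(\C)CCC=C(C)C)C(O)=C(C(C)=O)C1=O | intermediate
24 | (S)-2-acetyl-4-[(2E)-3,7-dimethylocta-2,6-dien-1-yl]-3-hydroxy-4-methyl-6-methylidenecyclohex-2-ene-1,5-dione (not isolated) | C=C1C(=O)[C@@](C)(C/C=C(\C)CCC=C(C)C)C(O)=C(C(C)=O)C1=O | intermediate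
25 | CNP0103039.1, (4R)-2-acetyl-6-{[3-butanoyl-5-[(8-butanoyl-5,7-dihydroxy-2,2-dimethyl-2H-chromen-6-yl)methyl]-2,4,6-trihydroxyphenyl]methyl}-4-[(2E)-3,7-dimethylocta-2,6-dien-1-yl]-3,5-dihydroxy-4-methylcyclohexa-2,5-dien-1-one | CCCC(=O)c1c(O)c(CC2=C(O)[C@@](C)(C/C=C(\C)CCC=C(C)C)C(O)=C(C(C)=O)C2=O)c(O)c(Cc2c(O)c3c(c(C(=O)CCC)c2O)OC(C)(C)C=C3)c1O | target

**Step count**
Total steps: 10. Longest linear sequence: 8 steps (1, 2, 3, 4, 5, 6, 7, 10).

**Steps most likely to fail**

Step 9 (proposed new method). The catalyst may discriminate poorly between the two faces of the flat phenoxide, whose flanks differ only one atom away from the reacting carbon. Alkylation may also go to the unsubstituted ring carbon with rearomatisation, or the E alkene may partly scramble through the π-allyl complex. The fallback sets out from 20 and uses known chemistry. Geminal C-alkylation with geranyl bromide and NaOMe in MeOH at 0 °C should give racemic 2-acetyl-4-[(2E)-3,7-dimethylocta-2,6-dien-1-yl]-3,5-dihydroxy-4-methylcyclohexa-2,5-dien-1-one F1, which is freed from the aromatic regioisomer by chromatography. It is then resolved by preparative supercritical-fluid chromatography on a polysaccharide carbamate chiral phase. The configuration is assigned by electronic circular dichroism against calculation, and the (R) enantiomer re-enters the route as 22.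

Step 4. Transfer of the isobutenyl group from boron may be slow, because the three ring oxygens make the iminium ion a weak electrophile and the only free phenol is tied to the ketone by a hydrogen bond. Protodeboronation of 8 at 90 °C may then win. The fallback sets out from 7. Addition of 2-methylprop-1-en-1-ylmagnesium bromide (3 equiv, THF, −40 °C; the aldehyde should react before the hindered, chelated ketone) should give the racemic allylic alcohol 1-[2-hydroxy-3-(1-hydroxy-3-methylbut-2-en-1-yl)-4,6-bis(prop-2-en-1-yloxy)phenyl]butan-1-one F2. Warming F2 with catalytic pyridinium p-toluenesulfonate in toluene at 50 °C dehydrates it to the same quinone methide 11, which closes to 12, where the route is rejoined.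

Step 10. Methylene trione 24 is released next to only about one equivalent of a large nucleophile, so its capture by ring B of 17 may be slower than its own side reactions. These are re-addition of Me2NH, hetero-Diels–Alder addition to the chromene or geranyl alkenes, and oligomerisation. The fallback reverses the order of bridging and sets out from 22. Mannich base 23 is made as in step 10 but warmed with a large excess of 3 (4 equiv, dioxane, 50 °C) to give the ring A–ring B dimer (4R)-2-acetyl-6-[(3-butanoyl-2,4,6-trihydroxyphenyl)methyl]-4-[(2E)-3,7-dimethylocta-2,6-dien-1-yl]-3,5-dihydroxy-4-methylcyclohexa-2,5-dien-1-one F3. Separately, 15 is quaternised with MeI in acetone to the methiodide 1-(8-butanoyl-5,7-dihydroxy-2,2-dimethyl-2H-chromen-6-yl)-N,N,N-trimethylmethanaminium iodide F4. F4 releases quinone methide 16 with NaHCO3 in MeCN at room temperature in the presence of F3, conditions mild enough for the bridge already present, and gives 25 directly.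

**Further compounds**
F1 | step 9 | racemic 2-acetyl-4-[(2E)-3,7-dimethylocta-2,6-dien-1-yl]-3,5-dihydroxy-4-methylcyclohexa-2,5-dien-1-one | C1=C(O)C(C)(C/C=C(\C)CCC=C(C)C)C(O)=C(C(C)=O)C1=O
F2 | step 4 | 1-[2-hydroxy-3-(1-hydroxy-3-methylbut-2-en-1-yl)-4,6-bis(prop-2-en-1-yloxy)phenyl]butan-1-one (racemic) | CCCC(=O)c1c(O)c(C(O)C=C(C)C)c(OCC=C)cc1OCC=C
F3 | step 10 | (4R)-2-acetyl-6-[(3-butanoyl-2,4,6-trihydroxyphenyl)methyl]-4-[(2E)-3,7-dimethylocta-2,6-dien-1-yl]-3,5-dihydroxy-4-methylcyclohexa-2,5-dien-1-one | CCCC(=O)c1c(O)cc(O)c(CC2=C(O)[C@@](C)(C/C=C(\C)CCC=C(C)C)C(O)=C(C(C)=O)C2=O)c1O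
F4 | step 10 | 1-(8-butanoyl-5,7-dihydroxy-2,2-dimethyl-2H-chromen-6-yl)-N,N,N-trimethylmethanaminium iodide | CCCC(=O)c1c(O)c(C[N+](C)(C)C)c(O)c2C=CC(C)(C)Oc12.[I-]
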